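Two mirror-image substrates race for the same partner on the same catalyst, and through that race one number holds still: the logarithm of the left-handed substrate's surviving fraction divided by that of the right-handed substrate. Divide one rate by the other and partner, catalyst and time drop out.

| flask | left-handed substrate | right-handed substrate | partner | protic impurity | precatalyst | remark | time |
|---|---|---|---|---|---|---|---|
| epsilon | 0.050 M | 0.050 M | 0.11 M | 0.015 M | 43 µM | run made earlier |  |
| eta | 0.050 M | 0.050 M | 0.13 M | 0.015 M | 43 µM | run made earlier |  |
| beta | 0.050 M | 0.050 M | 0.18 M | 0.015 M | 43 µM | run made earlier |  |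
| dawn | 0.050 M | 0.050 M | 0.150 M | 0.0150 M | 43 µM |  | 50 min |
| winter | 0.050 M | 0.050 M | 0.100 M | 0.0150 M | 43 µM |  | 50 min |

| run | time / min | right-handed substrate / % | left-handed substrate / % |
|---|---|---|---|
| epsilon | 5.00 | 46.4 | 39.7 |
| epsilon | 10.0 | 44.3 | 32.2 |
| epsilon | 15.0 | 41.1 | 26.1 |
| epsilon | 20.0 | 38.8 | 22.5 |
| epsilon | 25.0 | 37.0 | 19.6 |
| eta | 2.00 | 49.2 | 45.4 |
| eta | 6.00 | 45.2 | 35.7 |
| eta | 12.0 | 40.4 | 26.8 |
| eta | 20.0 | 36.9 | 19.1 |
| eta | 25.0 | 35.0 | 15.7 |
| beta | 5.00 | 45.2 | 33.6 |
| beta | 10.0 | 38.8 | 22.9 |
| beta | 15.0 | 35.5 | 16.6 |
| beta | 20.0 | 32.5 | 12.2 |
| beta | 25.0 | 29.7 | 9.2 |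

(scatter of a reading: 0.5 percentage points)
- catalyst is single-handed; left-handed substrate and right-handed substrate are mirror images of each other, charged as a racemate, each of them at the stated concentration
- steps under discussion: partner + catalyst + left-handed substrate -> catalyst + left-handed product; partner + catalyst + right-handed substrate -> catalyst + right-handed product; partner + protic impurity -> quenched reagent; precatalyst <-> catalyst; partner -> decomposition product
- an excess is the difference of the two amounts in percent of their sum
- an excess is below zero if the other one leads
- which one finishes higher in excess of right-handed substrate over left-handed substrate among what is left of the two ("neither" within 2 percentage points) (dawn / winter / neither)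
- excess of right-handed substrate over left-handed substrate among what is left of the two at the end, dawn
- excess of right-handed substrate over left-handed substrate among what is left of the two at the end, winter

Take the last beta reading; the two substrates are charged equally, so each starts at 0.5 of the total:

ln(9.2 % ÷ 0.5) / ln(29.7 % ÷ 0.5) = 3.25

That ratio, which carries the scatter of its readings, is my reading of the selectivity factor; the last eta reading gives 3.25.

Now my own ledger for partner in winter, booking the protic impurity first, one for one:

charged 0.100 M, less 0.0150 M to the impurity, leaves 0.0850 M for substrates, with nothing booked to decomposition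

That is less than the 0.100 M of substrate, so in winter partner is the limiting reagent. Dawn keeps 0.135 M, more than the substrate.

For pace, beta had a mean partner of about 0.134 M over 25.0 min. The logarithmic loss scales with mean partner times time, so try a mean of 0.0567 M for winter:

left-handed loss 1.43, right-handed loss 0.440
fractions left 24.0 % and 64.5 %
partner at the end 0.0292 M, so the mean is 0.0571 M

The books close near the mean I tried, and I reckon an excess of 45.7 %. Dawn, tried at 0.101 M, gives about 70.8 %.

The forecast says dawn, with 65 % for dawn and 42 % for winter, where in its words “partner starves”. My figures stand higher than these, in the same order.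

The flask puts dawn higher, the forecast's choice, with 66.8 % in dawn and 43.1 % in winter.

    partner + catalyst + left-handed substrate → catalyst + left-handed product (k = 1200 M⁻² s⁻¹)
    partner + catalyst + right-handed substrate → catalyst + right-handed product (k = 370 M⁻² s⁻¹)
    partner + protic impurity → quenched reagent (k = 1.30 M⁻¹ s⁻¹)
    precatalyst ⇌ catalyst (K = 0.220, k = 0.0100 s⁻¹)
    partner → decomposition product (k = 1.20 × 10⁻⁵ s⁻¹)

In winter, 66 % of the right-handed charge remains, and raised to the power 3.25 that gives 26.2 % for the left-handed charge, against 26 % in the flask. Now take the neighbour, winter with 0.060 M of protic impurity. Its quenched reagent holds 0.0600 M, leaving 0.0400 M of partner for other uses. At 50.0 min, 84 % of its right-handed charge remains, so the same power gives 56.8 % for the left-handed charge and an excess of 19.3 %. That flask holds 57 % of its left-handed charge and ends at an excess of 19.3 %.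

(Readings and results are calculated from invented constants; scatter was added.)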